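The numbers in the tables are calculated from invented constants, noise included.

The catalyst charged stays in a closed flask for as long as the flask runs. Two chemists dispute what that costs in the two new flasks.

the same everywhere: starting material 0.050 M
- south-west: protic impurity 0.025 M; free catalyst 0.019 mM; temperature −20 °C; run made earlier
- south: protic impurity 0.025 M; free catalyst 0.074 mM; temperature 5 °C; run made earlier
- Wednesday's: protic impurity 0.0250 M; free catalyst 0.025 mM; at 25 °C throughout; time 25 min
- Tuesday's: protic impurity 0.0250 M; free catalyst 0.10 mM; at 25 °C until 5.0 min, from then on at −15 °C; time 25 min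

| run | time / min | target / % | isomer of the product / % | starting material / % |
|---|---|---|---|---|
| south-west | 15.0 | 0 | 0 | 94 |
| south-west | 50.0 | 0 | 0 | 84 |
| south-west | 80.0 | 1 | 1 | 75 |
| south-west | 150 | 3 | 1 | 67 |
| south-west | 180 | 2 | 0 | 62 |
| south-west | 240 | 4 | 0 | 62 |
| south | 5.00 | 0 | 0 | 77 |
| south | 8.00 | 5 | 1 | 69 |
| south | 15.0 | 5 | 3 | 57 |
| south | 25.0 | 9 | 1 | 50 |
| south | 40.0 | 12 | 0 | 41 |
| south | 60.0 | 21 | 0 | 32 |

(scatter of a reading: 2 percentage points)



1. which one finishes higher in share of target in all that became target or isomer of the product ("neither" within 2 percentage points) (Wednesday's / Tuesday's / neither)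
2. share of target in all that became target or isomer of the product, Wednesday's
3. share of target in all that became target or isomer of the product, Tuesday's

The first chemist reads a fixed share. Summing the south run gives him roughly 90% target at 5 °C, and he concludes: “I see no solid dependence of selectivity on temperature or catalyst”. His forecast is 90% for Wednesday's, 89% for Tuesday's, and neither as the higher.

The second chemist holds a different view, and this reckoning is hers. She takes isomer to grow from target under the catalyst, at a rate κ·C·P, where κ is a rate constant, C the catalyst and P the target. Replace the rising target by its mean, 0.5 P at the end. The leak, isomer over target, is then L = κX, with X = 0.5 C t and t the time.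

For Wednesday's, X is 0.0187 M·s, the mean-target exposure. The south run has 0.133 M·s. Its last reading shows target 21% and isomer 0%, with a scatter of 2 percentage points. One scatter over that target, divided by the south run's X, gives a rough upper estimate of κ at 5 °C: 42.9 L mol⁻¹ min⁻¹.

She borrows the forecast's temperature factor of about 3, upward for 25 °C and downward for −15 °C. Her upper estimate of Wednesday's leak is then 4.02%. For Tuesday's, she counts the warm stretch by its mean and the target as standing whole through the cold stretch. That gives 6.08%. Her lower estimates of the share are 96.1% for Wednesday's and 94.3% for Tuesday's, both higher than the forecast .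

The simulation gives 98.0% for Wednesday's and 97.6% for Tuesday's, so the higher is neither. The forecast's verdict stands, but its shares are low by 8 points and 8.6 points.

    target + free catalyst ⇌ isomer of the product + free catalyst, rate k1*[free catalyst]*[target] forward; the back reaction follows from the equilibrium constant (K = 1.80, k = 62.0 L mol⁻¹ min⁻¹, Ea = 39.0 kJ mol⁻¹, ΔH = −55.0 kJ mol⁻¹)
    catalyst intermediate ⇌ free catalyst + target (K = 0.0970 M, k = 290 min⁻¹, Ea = 76.0 kJ mol⁻¹, ΔH = −45.0 kJ mol⁻¹)
    starting material + protic impurity → quenched substrate (k = 12.0 L mol⁻¹ min⁻¹, Ea = 58.0 kJ mol⁻¹)
    starting material + free catalyst → catalyst intermediate (k = 470 L mol⁻¹ min⁻¹, Ea = 56.0 kJ mol⁻¹)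
    (constants at 25 °C)

In Wednesday's at 25.0 min, the half-life of target by its forward passing into isomer is 8.2 h, long against the run's 25 min. Isomer stands there at 0.257% beside 12.7% of target. With k₁ from the scheme, the exposure 0.0187 M·s gives a share of 98.1%. Wednesday's recipe with 1.0 × 10⁻⁴ M of free catalyst has an exposure of 0.0750 M·s, which gives 92.8%. The first chemist's 90% stands 2 points from that flask, which gives 92.0%.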